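**Retrosynthetic overview**

1. The strategy rests on ring C of the lower (catechin) unit: C4 is a CH2 between ring A (C4a) and C3, and the bonds O1–C2 and C3–C4 flank the trans C2(aryl)/C3(O) pair. A retro oxa-[4+2] cuts both bonds to an o-quinone methide on lower ring A (C4 as the exocyclic CH2, O1 as the carbonyl oxygen) and an (E)-2-arylvinyl acetate.
2. The quinone methide comes from a salicyl alcohol, made by ortho-formylation and reduction of a phenol ring (from 3,5-bis(benzyloxy)phenol) that is attached 4β to the C4 cation of the middle unit.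
3. The upper–middle 4β→8 bond is a flavan-4-yl cation coupling. Both units come from (−)-epicatechin; the middle one keeps its C5 oxygen (as a silyl ether) during the coupling so that attack goes to C8 and not to C6 of a resorcinol-type ring, and that oxygen is then made a triflate.
4. Two spectator groups ride through the key step: Br at C8 of the upper unit (a cap against ring A acting as a nucleophile) and OTf at C5 of the middle unit. The last hydrogenolysis removes both together with the benzyl ethers, which gives the 5-deoxy middle unit.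
5. Ring order: rings A, B and C of the upper and middle units are present from the start, lower ring A is attached in step 12, and lower ring C is closed last (step 17) with ring B and the C3 oxygen already on the dienophile.

Key step: step 17

Remarks: flavan numbering is used; in each (2R) unit the C2 aryl group is α and β is the opposite face. Bn = benzyl, TBS = tert-butyldimethylsilyl, Tf = trifluoromethanesulfonyl. (−)-Epicatechin, 3,5-bis(benzyloxy)phenol and 3,4-bis(benzyloxy)benzaldehyde are assumed to be purchased.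

**Route**

Step 1
Reactants: 1 (−)-epicatechin
Product: 2 5,7,3′,4′-tetra-O-benzyl-(−)-epicatechin [(2R,3R)-5,7-bis(benzyloxy)-2-[3,4-bis(benzyloxy)phenyl]chroman-3-ol]
Conditions: BnBr (4.4 equiv), K2CO3, DMF, 0 °C → rt
Reagents that add atoms: benzyl bromide, BrCc1ccccc1
Why: Williamson etherification in which K2CO3 deprotonates only the four phenols (the secondary alcohol stays free) and the C2/C3 stereocentres of the chiral pool are not touched.

Step 2
Reactants: 2 5,7,3′,4′-tetra-O-benzyl-(−)-epicatechin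
Product: 3 3,5,7,3′,4′-penta-O-benzylepicatechin [(2R,3R)-3,5,7-tris(benzyloxy)-2-[3,4-bis(benzyloxy)phenyl]chroman]
Conditions: NaH, BnBr, Bu4NI (cat.), DMF, 0 °C → rt
Reagents that add atoms: benzyl bromide, BrCc1ccccc1
Why: Williamson etherification of the C3 alkoxide gives the benzyl ether that later steers both C4 substitutions to the β face.

Step 3
Reactants: 3 penta-O-benzylepicatechin
Product: 4 (2R,3R,4S)-3,5,7-tris(benzyloxy)-2-[3,4-bis(benzyloxy)phenyl]chroman-4-ol (4β-hydroxy)
Conditions: 2,3-dichloro-5,6-dicyano-1,4-benzoquinone (DDQ, 1.5 equiv), CH2Cl2/H2O, rt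
Reagents that add atoms: water, O
Why: DDQ benzylic oxidation: hydride abstraction from C4, activated by the trioxygenated ring A, gives the flavan-4-yl cation, which water should capture trans to the C3 benzyloxy group (the C4 configuration is of no consequence later).

Step 4
Reactants: 4 4β-hydroxy-penta-O-benzylepicatechin
Product: 5 (2R,3R,4S)-8-bromo-3,5,7-tris(benzyloxy)-2-[3,4-bis(benzyloxy)phenyl]chroman-4-ol (upper electrophile)
Conditions: NBS (1.05 equiv), CH2Cl2, −40 → 0 °C
Reagents that add atoms: N-bromosuccinimide, BrN1C(=O)CCC1=O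
Why: Electrophilic aromatic bromination: C8, flanked by the ring oxygen and one benzyloxy group, should react before C6, which lies between two benzyloxy groups, and the bromine then caps ring A against acting as a nucleophile in all later cation chemistry.

Step 5
Reactants: 4 4β-hydroxy-penta-O-benzylepicatechin
Product: 6 (2R,3S)-3,5,7-tris(benzyloxy)-2-[3,4-bis(benzyloxy)phenyl]chroman-4-one (2,3-cis)
Conditions: Dess–Martin periodinane, NaHCO3, CH2Cl2, rt
Reagents that add atoms: none
Why: Dess–Martin oxidation of the secondary benzylic alcohol under buffered, non-enolising conditions should keep the 2,3-cis configuration.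

Step 6
Reactants: 6 penta-O-benzyl 4-ketone
Product: 7 (2R,3S)-3,7-bis(benzyloxy)-2-[3,4-bis(benzyloxy)phenyl]-5-hydroxychroman-4-one
Conditions: BCl3 (1.1 equiv), CH2Cl2, −78 °C; then aq. NaHCO3
Reagents that add atoms: none
Why: Chelation-controlled Lewis acid ether cleavage: BCl3 bound to the C4 carbonyl reaches only the peri benzyl ether at C5, which should be cleaved at −78 °C with one equivalent while the other benzyl ethers stay.

Step 7
Reactants: 7 5-hydroxy 4-ketone
Product: 9 (2R,3S,4S)-3,7-bis(benzyloxy)-2-[3,4-bis(benzyloxy)phenyl]-4-[(2,6-dimethylphenyl)sulfanyl]chroman-5-ol (4β-thioether), via flavan-4-ol 8 (not isolated)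
Conditions: NaBH4, THF/EtOH, 0 °C; then 2,6-Me2C6H3SH (3 equiv), AcOH, 0 °C → rt
Reagents that add atoms: 2,6-dimethylbenzenethiol, Cc1cccc(C)c1S
Why: NaBH4 reduction gives the 2-hydroxybenzylic alcohol 8, which under weak acid ionises (SN1 through a quinone-methide-like cation) and is captured by the thiol trans to the C3 benzyloxy group (thiolysis of a flavan-4-ol), so C4 should be set as 4β.

Step 8
Reactants: 9 5-hydroxy 4β-thioether
Product: 10 (2R,3S,4S)-3,7-bis(benzyloxy)-2-[3,4-bis(benzyloxy)phenyl]-5-(tert-butyldimethylsilyloxy)-4-[(2,6-dimethylphenyl)sulfanyl]chroman (middle nucleophile)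
Conditions: TBSOTf, 2,6-lutidine, CH2Cl2, 0 °C
Reagents that add atoms: tert-butyldimethylsilyl trifluoromethanesulfonate, C[Si](C)(OS(=O)(=O)C(F)(F)F)C(C)(C)C
Why: Silyl ether formation at the only free hydroxyl restores a third oxygen donor on ring A and marks the C5 oxygen for later removal.

Step 9
Reactants: 5 8-bromo 4β-ol (upper electrophile); 10 silyl ether thioether (middle nucleophile)
Product: 11 [8-bromo-3,5,7,3′,4′-penta-O-benzylepicatechin]-(4β→8)-[3,7,3′,4′-tetra-O-benzyl-5-O-TBS-4β-(2,6-dimethylphenylsulfanyl)epicatechin]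
Conditions: BF3·OEt2 (0.3 equiv), 4 Å MS, CH2Cl2, −78 → −40 °C; 10 in slight excess
Reagents that add atoms: none
Why: Friedel–Crafts alkylation by the flavan-4-yl cation with orthogonal activation: the hard Lewis acid ionises the C4–OH of 5 but not the C–S bond of 10, ring A of 10 with three oxygen donors should be attacked at C8 (C6 is shielded between OTBS and OBn), and approach trans to the C3 benzyloxy group sets the new C4 centre as 4β.

Step 10
Reactants: 11 dimer silyl ether
Product: 12 [8-bromo-penta-O-benzylepicatechin]-(4β→8)-[3,7,3′,4′-tetra-O-benzyl-4β-(2,6-dimethylphenylsulfanyl)epicatechin] with free C5–OH on the middle unit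
Conditions: Bu4NF, AcOH, THF, 0 °C
Reagents that add atoms: none
Why: Fluoride-induced cleavage of the aryl silyl ether, buffered with acetic acid so that the phenoxide does not expel the neighbouring thiolate.

Step 11
Reactants: 12 dimer phenol
Product: 13 [8-bromo-penta-O-benzylepicatechin]-(4β→8)-[3,7,3′,4′-tetra-O-benzyl-5-O-triflyl-4β-(2,6-dimethylphenylsulfanyl)epicatechin]
Conditions: PhNTf2, Et3N, DMAP (cat.), CH2Cl2, 0 °C → rt
Reagents that add atoms: N-phenylbis(trifluoromethanesulfonimide), O=S(=O)(N(c1ccccc1)S(=O)(=O)C(F)(F)F)C(F)(F)F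
Why: Sulfonylation of the phenol with a mild triflating agent turns the C5 oxygen into a group that hydrogenolysis removes and that makes ring A of the middle unit a poor leaving group in the later acid steps.

Step 12
Reactants: 13 dimer triflate thioether; 14 3,5-bis(benzyloxy)phenol
Product: 15 [8-bromo-penta-O-benzylepicatechin]-(4β→8)-[3,7,3′,4′-tetra-O-benzyl-5-O-triflylepicatechin] carrying a 2-hydroxy-4,6-bis(benzyloxy)phenyl group at C4β of the middle unit
Conditions: AgBF4 (1.5 equiv), 14 (4 equiv), 4 Å MS, CH2Cl2/THF, 0 °C → rt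
Reagents that add atoms: none
Why: Thiophilic activation by the silver salt ionises the C4–S bond (SN1), and the phenol should be alkylated at the carbon ortho to its hydroxyl, directly or by O-alkylation and ortho O→C shift (Friedel–Crafts alkylation), from the face trans to the C3 benzyloxy group (4β), the position between the two benzyloxy groups being the hindered one.

Step 13
Reactants: 15 dimer phenol
Product: 16 the same dimer carrying a 3-formyl-2-hydroxy-4,6-bis(benzyloxy)phenyl group at C4β of the middle unit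
Conditions: MgCl2, Et3N, (CH2O)n, MeCN, reflux
Reagents that add atoms: paraformaldehyde (as formaldehyde), C=O
Why: Casnati–Skattebøl ortho-formylation: the magnesium phenoxide delivers formaldehyde to the only free ortho carbon and the hydroxymethyl intermediate is oxidised by a second formaldehyde.

Step 14
Reactants: 16 salicylaldehyde
Product: 17 the same dimer carrying a 2-hydroxy-3-(hydroxymethyl)-4,6-bis(benzyloxy)phenyl group at C4β of the middle unit (key-step precursor)
Conditions: NaBH4, THF/EtOH, 0 °C; used at once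
Reagents that add atoms: none
Why: NaBH4 reduction of the aldehyde under basic conditions gives the acid-sensitive salicyl alcohol without ionising it.

Step 15
Reactants: 18 3,4-bis(benzyloxy)benzaldehyde
Product: 20 2-[3,4-bis(benzyloxy)phenyl]acetaldehyde, via methyl enol ether 19 (not isolated)
Conditions: MeOCH2PPh3Cl, KOtBu, THF, 0 °C → rt; then 2 M HCl, THF, 50 °C
Reagents that add atoms: (methoxymethyl)triphenylphosphonium chloride, COC[P+](c1ccccc1)(c1ccccc1)c1ccccc1.[Cl-]; water, O
Why: Wittig methoxymethylenation followed by acid hydrolysis of the enol ether (one-carbon homologation of an aldehyde).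

Step 16
Reactants: 20 2-[3,4-bis(benzyloxy)phenyl]acetaldehyde
Product: 21 (E)-2-[3,4-bis(benzyloxy)phenyl]vinyl acetate
Conditions: Ac2O, KOAc, 110 °C; E isomer crystallised
Reagents that add atoms: acetic anhydride, CC(=O)OC(C)=O
Why: Enol acetylation of the aldehyde under equilibrating conditions (O-acylation of the enolate), the more stable E isomer being separated from the Z isomer by crystallisation.

Step 17
Reactants: 17 salicyl alcohol (key-step precursor); 21 (E)-2-[3,4-bis(benzyloxy)phenyl]vinyl acetate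
Product: 23 [8-bromo-penta-O-benzylepicatechin]-(4β→8)-[3,7,3′,4′-tetra-O-benzyl-5-O-triflylepicatechin]-(4β→8)-[3-O-acetyl-5,7,3′,4′-tetra-O-benzylcatechin], via o-quinone methide 22 (not isolated)
Conditions: 21 (8 equiv), 3,3′-bis(2,4,6-triisopropylphenyl)-1,1′-binaphthalene-2,2′-diyl hydrogen phosphate (10 mol %, enantiomer giving the (2R,3S) lower unit), 4 Å MS, CH2Cl2, 0 °C → rt; 17 added slowly
Reagents that add atoms: none
Why: Proposed new method: the phosphoric acid protonates the benzylic hydroxyl of 17, water leaves and the o-quinone methide 22 stays hydrogen-bonded through its carbonyl oxygen to the chiral phosphate, then its exocyclic CH2 (largest LUMO coefficient) is attacked by the acetoxy-bearing carbon of 21 while the quinone methide oxygen closes onto the benzylic carbon in an asynchronous concerted inverse-electron-demand oxa-[4+2] cycloaddition. The closest known reaction type is the Brønsted-acid-catalysed [4+2] addition of o-quinone methides generated in situ to electron-rich β-substituted styrenes, which gives trans-2-aryl-3-substituted chromans; an enol ester as the styrene β-substituent and catalyst control beside a stereogenic benzylic substituent are extensions. Ring C of the lower unit is closed by intermolecular [4+2] annulation, O1–C2 and C3–C4 forming in one operation to a six-membered ring. The trans relationship of C2 and C3 follows from suprafacial addition to the E alkene, and the absolute configuration (2R,3S) is set by the face of 22 that the chiral phosphate leaves open, reinforced or opposed by the C4 centre of the middle unit, which sits ortho to the quinone methide oxygen, so both hands of the acid are tried and the matched one is used. Regioselectivity is needed and is secured by the 3,4-bis(benzyloxy)phenyl group, which stabilises positive charge at the benzylic carbon far better than the acetoxy group does at its carbon, and the 4→8 sense of fusion is fixed because the only free phenolic oxygen is the one flanked by the middle unit. Chemoselectivity against alkylation of aromatic rings by 22 is helped by the bromine cap and the triflate on the other A rings, by slow addition of 17 and by the excess of 21.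

Step 18
Reactants: 23 protected trimer acetate
Product: 24 [8-bromo-penta-O-benzylepicatechin]-(4β→8)-[3,7,3′,4′-tetra-O-benzyl-5-O-triflylepicatechin]-(4β→8)-[5,7,3′,4′-tetra-O-benzylcatechin] (free C3–OH on the lower unit)
Conditions: iBu2AlH, CH2Cl2, −78 °C
Reagents that add atoms: none
Why: Reductive cleavage of the acetate by the aluminium hydride at low temperature, chosen over basic methanolysis because the aryl triflate would not be safe toward alkoxide.

Step 19
Reactants: 24 protected trimer alcohol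
Product: 25 epicatechin-(4β→8)-[(2R,3R,4R)-7,3′,4′-trihydroxyflavan-3-ol]-(4β→8)-catechin (CNP0270097.1)
Conditions: H2 (1–3 bar), Pd(OH)2/C, Et3N, THF/MeOH/H2O, rt
Reagents that add atoms: none
Why: Palladium-catalysed hydrogenolysis should remove the thirteen benzyl ethers, the aryl bromide and the aryl triflate (C–O hydrogenolysis of an aryl sulfonate) in one operation, the amine taking up HBr and TfOH so that the interflavan bonds survive.

**Compound list**

1 | (−)-epicatechin | Oc1cc(O)c2c(c1)O[C@H](c1ccc(O)c(O)c1)[C@H](O)C2 | starting material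
2 | 5,7,3′,4′-tetra-O-benzyl-(−)-epicatechin | c9ccccc9COc1cc(OCc9ccccc9)c2c(c1)O[C@H](c7ccc(OCc9ccccc9)c(OCc9ccccc9)c7)[C@H](O)C2 | intermediate
3 | 3,5,7,3′,4′-penta-O-benzylepicatechin | c9ccccc9COc1cc(OCc9ccccc9)c2c(c1)O[C@H](c7ccc(OCc9ccccc9)c(OCc9ccccc9)c7)[C@H](OCc9ccccc9)C2 | intermediate
4 | (2R,3R,4S)-3,5,7-tris(benzyloxy)-2-[3,4-bis(benzyloxy)phenyl]chroman-4-ol | c9ccccc9COc1cc(OCc9ccccc9)c2c(c1)O[C@H](c7ccc(OCc9ccccc9)c(OCc9ccccc9)c7)[C@H](OCc9ccccc9)[C@H]2O | intermediate
5 | (2R,3R,4S)-8-bromo-3,5,7-tris(benzyloxy)-2-[3,4-bis(benzyloxy)phenyl]chroman-4-ol | c9ccccc9COc1cc(OCc9ccccc9)c2c(c1Br)O[C@H](c7ccc(OCc9ccccc9)c(OCc9ccccc9)c7)[C@H](OCc9ccccc9)[C@H]2O | intermediate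
6 | (2R,3S)-3,5,7-tris(benzyloxy)-2-[3,4-bis(benzyloxy)phenyl]chroman-4-one | c9ccccc9COc1cc(OCc9ccccc9)c2c(c1)O[C@H](c7ccc(OCc9ccccc9)c(OCc9ccccc9)c7)[C@H](OCc9ccccc9)C2=O | intermediate
7 | (2R,3S)-3,7-bis(benzyloxy)-2-[3,4-bis(benzyloxy)phenyl]-5-hydroxychroman-4-one | c9ccccc9COc1cc(O)c2c(c1)O[C@H](c7ccc(OCc9ccccc9)c(OCc9ccccc9)c7)[C@H](OCc9ccccc9)C2=O | intermediate
8 | (2R,3R,4R)-3,7-bis(benzyloxy)-2-[3,4-bis(benzyloxy)phenyl]chroman-4,5-diol (4α-ol expected; C4 configuration is lost on ionisation) | c9ccccc9COc1cc(O)c2c(c1)O[C@H](c7ccc(OCc9ccccc9)c(OCc9ccccc9)c7)[C@H](OCc9ccccc9)[C@@H]2O | intermediate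
9 | (2R,3S,4S)-3,7-bis(benzyloxy)-2-[3,4-bis(benzyloxy)phenyl]-4-[(2,6-dimethylphenyl)sulfanyl]chroman-5-ol | c9ccccc9COc1cc(O)c2c(c1)O[C@H](c7ccc(OCc9ccccc9)c(OCc9ccccc9)c7)[C@H](OCc9ccccc9)[C@H]2Sc3c(C)cccc3C | intermediate
10 | (2R,3S,4S)-3,7-bis(benzyloxy)-2-[3,4-bis(benzyloxy)phenyl]-5-(tert-butyldimethylsilyloxy)-4-[(2,6-dimethylphenyl)sulfanyl]chroman | c9ccccc9COc1cc(O[Si](C)(C)C(C)(C)C)c2c(c1)O[C@H](c7ccc(OCc9ccccc9)c(OCc9ccccc9)c7)[C@H](OCc9ccccc9)[C@H]2Sc3c(C)cccc3C | intermediate
11 | upper–middle dimer, middle unit 5-OTBS and 4β-S(2,6-dimethylphenyl), upper unit 8-Br | c9ccccc9COc1cc(OCc9ccccc9)c2c(c1Br)O[C@H](c7ccc(OCc9ccccc9)c(OCc9ccccc9)c7)[C@H](OCc9ccccc9)[C@H]2c1c(OCc9ccccc9)cc(O[Si](C)(C)C(C)(C)C)c2c1O[C@H](c7ccc(OCc9ccccc9)c(OCc9ccccc9)c7)[C@H](OCc9ccccc9)[C@H]2Sc3c(C)cccc3C | intermediate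
12 | upper–middle dimer, middle unit 5-OH and 4β-S(2,6-dimethylphenyl) | c9ccccc9COc1cc(OCc9ccccc9)c2c(c1Br)O[C@H](c7ccc(OCc9ccccc9)c(OCc9ccccc9)c7)[C@H](OCc9ccccc9)[C@H]2c1c(OCc9ccccc9)cc(O)c2c1O[C@H](c7ccc(OCc9ccccc9)c(OCc9ccccc9)c7)[C@H](OCc9ccccc9)[C@H]2Sc3c(C)cccc3C | intermediate
13 | upper–middle dimer, middle unit 5-OTf and 4β-S(2,6-dimethylphenyl) | c9ccccc9COc1cc(OCc9ccccc9)c2c(c1Br)O[C@H](c7ccc(OCc9ccccc9)c(OCc9ccccc9)c7)[C@H](OCc9ccccc9)[C@H]2c1c(OCc9ccccc9)cc(OS(=O)(=O)C(F)(F)F)c2c1O[C@H](c7ccc(OCc9ccccc9)c(OCc9ccccc9)c7)[C@H](OCc9ccccc9)[C@H]2Sc3c(C)cccc3C | intermediate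
14 | 3,5-bis(benzyloxy)phenol | Oc1cc(OCc2ccccc2)cc(OCc2ccccc2)c1 | starting material
15 | dimer with 2-hydroxy-4,6-bis(benzyloxy)phenyl at C4β of the middle unit | c9ccccc9COc1cc(OCc9ccccc9)c2c(c1Br)O[C@H](c7ccc(OCc9ccccc9)c(OCc9ccccc9)c7)[C@H](OCc9ccccc9)[C@H]2c1c(OCc9ccccc9)cc(OS(=O)(=O)C(F)(F)F)c2c1O[C@H](c7ccc(OCc9ccccc9)c(OCc9ccccc9)c7)[C@H](OCc9ccccc9)[C@H]2c1c(OCc9ccccc9)cc(OCc9ccccc9)cc1O | intermediate
16 | dimer with 3-formyl-2-hydroxy-4,6-bis(benzyloxy)phenyl at C4β of the middle unit | c9ccccc9COc1cc(OCc9ccccc9)c2c(c1Br)O[C@H](c7ccc(OCc9ccccc9)c(OCc9ccccc9)c7)[C@H](OCc9ccccc9)[C@H]2c1c(OCc9ccccc9)cc(OS(=O)(=O)C(F)(F)F)c2c1O[C@H](c7ccc(OCc9ccccc9)c(OCc9ccccc9)c7)[C@H](OCc9ccccc9)[C@H]2c1c(OCc9ccccc9)cc(OCc9ccccc9)c(C=O)c1O | intermediate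
17 | dimer with 2-hydroxy-3-(hydroxymethyl)-4,6-bis(benzyloxy)phenyl at C4β of the middle unit (key-step precursor) | c9ccccc9COc1cc(OCc9ccccc9)c2c(c1Br)O[C@H](c7ccc(OCc9ccccc9)c(OCc9ccccc9)c7)[C@H](OCc9ccccc9)[C@H]2c1c(OCc9ccccc9)cc(OS(=O)(=O)C(F)(F)F)c2c1O[C@H](c7ccc(OCc9ccccc9)c(OCc9ccccc9)c7)[C@H](OCc9ccccc9)[C@H]2c1c(OCc9ccccc9)cc(OCc9ccccc9)c(CO)c1O | intermediate
18 | 3,4-bis(benzyloxy)benzaldehyde | O=Cc1ccc(OCc2ccccc2)c(OCc2ccccc2)c1 | starting material
19 | 1,2-bis(benzyloxy)-4-(2-methoxyvinyl)benzene (E/Z mixture) | COC=Cc1ccc(OCc2ccccc2)c(OCc2ccccc2)c1 | intermediate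
20 | 2-[3,4-bis(benzyloxy)phenyl]acetaldehyde | O=CCc1ccc(OCc2ccccc2)c(OCc2ccccc2)c1 | intermediate
21 | (E)-2-[3,4-bis(benzyloxy)phenyl]vinyl acetate | CC(=O)O/C=C/c1ccc(OCc2ccccc2)c(OCc2ccccc2)c1 | intermediate
22 | dimer with 3,5-bis(benzyloxy)-6-methylidene-1-oxocyclohexa-2,4-dien-2-yl at C4β of the middle unit (o-quinone methide) | c9ccccc9COc1cc(OCc9ccccc9)c2c(c1Br)O[C@H](c7ccc(OCc9ccccc9)c(OCc9ccccc9)c7)[C@H](OCc9ccccc9)[C@H]2c1c(OCc9ccccc9)cc(OS(=O)(=O)C(F)(F)F)c2c1O[C@H](c7ccc(OCc9ccccc9)c(OCc9ccccc9)c7)[C@H](OCc9ccccc9)[C@H]2C1=C(OCc9ccccc9)C=C(OCc9ccccc9)C(=C)C1=O | intermediate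
23 | protected trimer, lower unit (2R,3S) with 3-O-acetyl, upper 8-Br, middle 5-OTf (key-step product) | c9ccccc9COc1cc(OCc9ccccc9)c2c(c1Br)O[C@H](c7ccc(OCc9ccccc9)c(OCc9ccccc9)c7)[C@H](OCc9ccccc9)[C@H]2c1c(OCc9ccccc9)cc(OS(=O)(=O)C(F)(F)F)c2c1O[C@H](c7ccc(OCc9ccccc9)c(OCc9ccccc9)c7)[C@H](OCc9ccccc9)[C@H]2c1c(OCc9ccccc9)cc(OCc9ccccc9)c2c1O[C@H](c7ccc(OCc9ccccc9)c(OCc9ccccc9)c7)[C@@H](OC(C)=O)C2 | intermediate
24 | protected trimer with free lower C3–OH, upper 8-Br, middle 5-OTf | c9ccccc9COc1cc(OCc9ccccc9)c2c(c1Br)O[C@H](c7ccc(OCc9ccccc9)c(OCc9ccccc9)c7)[C@H](OCc9ccccc9)[C@H]2c1c(OCc9ccccc9)cc(OS(=O)(=O)C(F)(F)F)c2c1O[C@H](c7ccc(OCc9ccccc9)c(OCc9ccccc9)c7)[C@H](OCc9ccccc9)[C@H]2c1c(OCc9ccccc9)cc(OCc9ccccc9)c2c1O[C@H](c7ccc(OCc9ccccc9)c(OCc9ccccc9)c7)[C@@H](O)C2 | intermediate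
25 | CNP0270097.1, epicatechin-(4β→8)-[(2R,3R,4R)-7,3′,4′-trihydroxyflavan-3-ol]-(4β→8)-catechin | Oc1cc(O)c2c(c1)O[C@H](c1ccc(O)c(O)c1)[C@H](O)[C@H]2c1c(O)ccc2c1O[C@H](c1ccc(O)c(O)c1)[C@H](O)[C@H]2c1c(O)cc(O)c2c1O[C@H](c1ccc(O)c(O)c1)[C@@H](O)C2 | target

**Count and risks**

Total step count: 19. Longest linear sequence: 16 steps (1, 2, 3, 5, 6, 7, 8, 9, 10, 11, 12, 13, 14, 17, 18, 19).

Steps most likely to fail:

Step 17 (key step). What may go wrong: poor facial selectivity (the catalyst and the middle-unit C4 centre working against each other), alkylation of aromatic rings by the quinone methide instead of cycloaddition, or addition in the reversed orientation. Fallback with known chemistry: the lower unit is taken from the chiral pool. Commercial (+)-catechin is benzylated (BnBr, K2CO3, DMF) to 5,7,3′,4′-tetra-O-benzyl-(+)-catechin F1. The thioether 13 is then coupled with F1 (3 equiv) under AgBF4 in CH2Cl2/THF, the same thiophilic activation as in step 12; C8 of benzylated catechin is the established site of attack and approach trans to the C3 benzyloxy group gives 4β. This fallback sets out from compound 13 and gives compound 24 directly, where it comes back to the route before step 19.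

Step 12. What may go wrong: attack of the phenol through oxygen without the O→C shift, attack at the carbon para to the hydroxyl, or slow ionisation beside the triflate. Fallback: the nucleophile is changed to a protected salicyl alcohol with no free phenol. Commercial 2,4,6-trihydroxybenzaldehyde is dibenzylated (BnBr, K2CO3, acetone; the hydrogen-bonded hydroxyl stays) to 2,4-bis(benzyloxy)-6-hydroxybenzaldehyde F2, reduced (NaBH4) to 3,5-bis(benzyloxy)-2-(hydroxymethyl)phenol F3, and closed with 2,2-dimethoxypropane and pyridinium p-toluenesulfonate to 5,7-bis(benzyloxy)-2,2-dimethyl-4H-1,3-benzodioxine F4. AgBF4-mediated coupling of 13 with F4 should go to C8 of F4, the position between the ring oxygen and a benzyloxy group, as in benzylated catechins, and gives the dimer acetonide F5. Hydrolysis of F5 (AcOH/H2O/THF, 40 °C) gives the salicyl alcohol. This fallback sets out from compound 13 and comes back to the route at compound 17, replacing steps 12 to 14.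

Step 19. What may go wrong: incomplete hydrogenolysis of the aryl triflate (or S–O cleavage back to the phenol), slowing of benzyl ether cleavage by the amine, or acid-induced cleavage of interflavan bonds. Fallback: the two non-benzyl groups are removed first in solution. Compound 24 is treated with Pd(OAc)2, 1,1′-bis(diphenylphosphino)ferrocene, HCO2H and Et3N in DMF at 70 °C (formate reduction of the aryl triflate and aryl bromide) to give the tridecabenzyl ether F6, which is then hydrogenolysed under neutral conditions (H2, Pd(OH)2/C, THF/MeOH). This fallback sets out from compound 24 and comes back to the route at compound 25.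

**Further compounds**

F1 | step 17 | 5,7,3′,4′-tetra-O-benzyl-(+)-catechin | c9ccccc9COc1cc(OCc9ccccc9)c2c(c1)O[C@H](c7ccc(OCc9ccccc9)c(OCc9ccccc9)c7)[C@@H](O)C2
F2 | step 12 | 2,4-bis(benzyloxy)-6-hydroxybenzaldehyde | O=Cc1c(O)cc(OCc2ccccc2)cc1OCc1ccccc1
F3 | step 12 | 3,5-bis(benzyloxy)-2-(hydroxymethyl)phenol | OCc1c(O)cc(OCc2ccccc2)cc1OCc1ccccc1
F4 | step 12 | 5,7-bis(benzyloxy)-2,2-dimethyl-4H-1,3-benzodioxine | CC1(C)OCc2c(OCc3ccccc3)cc(OCc3ccccc3)cc2O1
F5 | step 12 | dimer (upper 8-Br, middle 5-OTf) with 5,7-bis(benzyloxy)-2,2-dimethyl-4H-1,3-benzodioxin-8-yl at C4β of the middle unit | c9ccccc9COc1cc(OCc9ccccc9)c2c(c1Br)O[C@H](c7ccc(OCc9ccccc9)c(OCc9ccccc9)c7)[C@H](OCc9ccccc9)[C@H]2c1c(OCc9ccccc9)cc(OS(=O)(=O)C(F)(F)F)c2c1O[C@H](c7ccc(OCc9ccccc9)c(OCc9ccccc9)c7)[C@H](OCc9ccccc9)[C@H]2c1c(OCc9ccccc9)cc(OCc9ccccc9)c2COC(C)(C)Oc12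
F6 | step 19 | tridecabenzyl ether of the target (no bromine, no triflate, free lower C3–OH) | c9ccccc9COc1cc(OCc9ccccc9)c2c(c1)O[C@H](c7ccc(OCc9ccccc9)c(OCc9ccccc9)c7)[C@H](OCc9ccccc9)[C@H]2c1c(OCc9ccccc9)ccc2c1O[C@H](c7ccc(OCc9ccccc9)c(OCc9ccccc9)c7)[C@H](OCc9ccccc9)[C@H]2c1c(OCc9ccccc9)cc(OCc9ccccc9)c2c1O[C@H](c7ccc(OCc9ccccc9)c(OCc9ccccc9)c7)[C@@H](O)C2
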